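The route rests on cutting the bond between C8 of one coumarin and ring carbon C2 (cyclohexene numbering: C1 quaternary, C2 aryl-bearing, C3=C4 alkene, methyl on C4). The key step exploits that C2 is one terminus of the allyl unit C2–C3–C4. All regio- and stereoisomeric allylic chlorides collapse to one allyl radical, which a chiral nickel catalyst couples with the coumarin-8-ylzinc reagent at the hydrogen-bearing terminus. One operation joins the two halves, places the C3=C4 alkene and sets C2. Its precursor is an epimer mixture of a tertiary allylic alcohol with the alkene at C2=C3, grown from an enantioselective Diels–Alder adduct that fixes C1.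

Key step: step 7

Assumption: the antipodes written for the TADDOL (step 3) and the pybox ligand (step 7) are taken to deliver the drawn configurations. Both controllers are sold in either form, so a reversed sense of induction is met by exchanging the antipode.

Step 1
Reactants: 1 umbelliferone (7-hydroxychromen-2-one)
Product: 2 7-hydroxy-8-iodochromen-2-one
Conditions: I2 (1 equiv), KI, aq NH3, 0 °C to rt; acidic work-up
Reagents that add atoms: iodine, II
Why: Electrophilic aromatic iodination of the phenoxide, which should go to C8 because this carbon lies ortho to the 7-oxygen and between two oxygen-bearing carbons and is the most nucleophilic site of umbelliferone in base.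

Step 2
Reactants: 2 7-hydroxy-8-iodochromen-2-one
Product: 3 8-iodo-7-methoxychromen-2-one
Conditions: MeI, K2CO3, acetone, reflux
Reagents that add atoms: iodomethane, CI
Why: Williamson ether synthesis on the acidic 7-phenol, with a carbonate base that leaves the lactone and the aryl iodide untouched.

Step 3
Reactants: 4 (E)-3-(tert-butyldimethylsilyloxy)-N,N-dimethylbuta-1,3-dien-1-amine; 5 methacrolein
Product: 6 (1S,2R)-4-(tert-butyldimethylsilyloxy)-2-(dimethylamino)-1-methylcyclohex-3-ene-1-carbaldehyde
Conditions: (R,R)-1-naphthyl-TADDOL (20 mol%), toluene, −80 °C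
Reagents that add atoms: none
Why: Hydrogen-bond-catalysed enantioselective Diels–Alder reaction, in which both donor groups of 4 direct its amino-bearing terminus to the α-carbon of 5, the TADDOL-bound aldehyde is attacked on one face only and thereby sets the quaternary carbon, and endo approach places NMe2 cis to CHO at a centre that step 4 removes.

Step 4
Reactants: 6 (1S,2R)-4-(tert-butyldimethylsilyloxy)-2-(dimethylamino)-1-methylcyclohex-3-ene-1-carbaldehyde
Product: 8 (R)-4-ethenyl-4-methylcyclohex-2-en-1-one, via vinyl silyl enol ether amine 7 (not isolated)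
Conditions: Ph3PCH3Br, KHMDS, THF, 0 °C, then 6, −78 °C to rt; then 2 M aq HCl, THF, rt
Reagents that add atoms: methyltriphenylphosphonium bromide, C[P+](c1ccccc1)(c1ccccc1)c1ccccc1.[Br-]
Why: Wittig methylenation of a non-enolisable aldehyde followed by acid hydrolysis of the silyl enol ether and E1cB loss of dimethylamine from the β-amino ketone, none of which can touch the quaternary carbon.

Step 5
Reactants: 8 (R)-4-ethenyl-4-methylcyclohex-2-en-1-one
Product: 9 (4R)-4-ethenyl-1,4-dimethylcyclohex-2-en-1-ol (both carbinol epimers)
Conditions: MeLi, Et2O, −78 °C; then H2O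
Reagents that add atoms: methyllithium, [Li]C
Why: 1,2-Addition of a hard organolithium to the enone carbonyl, which should give both carbinol epimers because the quaternary carbon is remote, a mixture that is carried on since step 7 erases this centre.

Step 6
Reactants: 9 (4R)-4-ethenyl-1,4-dimethylcyclohex-2-en-1-ol; 3 8-iodo-7-methoxychromen-2-one
Product: 10 8-{(E)-2-[(1R)-4-hydroxy-1,4-dimethylcyclohex-2-en-1-yl]ethenyl}-7-methoxychromen-2-one (both C4 epimers)
Conditions: Pd(OAc)2 (5 mol%), n-Bu4NCl, NaHCO3, DMF, 70 °C
Reagents that add atoms: none
Why: Heck reaction, in which the aryl–palladium species adds to the unhindered CH2 terminus of the vinyl group, the quaternary neighbour leaves only the benzylic hydrogens for syn β-hydride elimination so that the E-styrene should result, and the ring alkene between two fully substituted carbons stays inert.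

Step 7
Reactants: 10 8-{(E)-2-[(1R)-4-hydroxy-1,4-dimethylcyclohex-2-en-1-yl]ethenyl}-7-methoxychromen-2-one; 3 8-iodo-7-methoxychromen-2-one
Product: 14 7-methoxy-8-{(E)-2-[(1R,2R)-2-(7-methoxy-2-oxochromen-8-yl)-1,4-dimethylcyclohex-3-en-1-yl]ethenyl}chromen-2-one (CNP0156435.1), via secondary allylic chlorides 11 (not isolated), via tertiary allylic chlorides 12 (not isolated), via coumarin-8-ylzinc iodide 13 (not isolated)
Conditions: (i) 10, SOCl2, Et2O, −20 °C, volatiles removed in vacuo; (ii) 3, Zn dust, LiCl, THF, 40 °C; (iii) both solutions combined, NiCl2·glyme (10 mol%), (S,S)-CH2CH2Ph-pybox (13 mol%), NaCl, DMA/THF, −10 °C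
Reagents that add atoms: none
Why: Proposed new method: thionyl chloride turns both carbinol epimers of 10 into the regio- and stereoisomeric allylic chlorides 11 and 12, and chlorine abstraction by nickel(I) converts each of them into the same planar allyl radical over C2–C3–C4, so that the configuration at the former carbinol carbon no longer counts. The radical is captured by the aryl–nickel(II) pybox complex formed from 13, and reductive elimination from nickel(III) forms the C8–C2 bond and leaves the alkene at C3=C4. The closest known reaction types are the stereoconvergent nickel/pybox Negishi couplings of racemic secondary allylic chlorides with alkylzinc reagents and of racemic propargylic or benzylic halides with arylzinc reagents, and the rhodium-catalysed asymmetric arylation of racemic cyclic allyl chlorides; the pairing of an arylzinc with a cyclic, trisubstituted allyl unit next to a quaternary carbon has not been shown. No ring is closed; the one new stereocentre C2 is set by the chiral ligand, which distinguishes the quaternary C1 from the sp2 carbon C3 at the reacting terminus, while methyl and E-alkenyl on C1 are close in size, so that the bias of the substrate should be small and the minor enantiomer of 10 should end as a separable diastereomer. The step needs bond formation at C2 and not at C4, which the substrate secures because C4 is the fully substituted, methyl-bearing terminus, and it needs the lactones and the styryl alkene to stay untouched, which the low nucleophilicity of an arylzinc at −10 °C secures.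

Compound list
1 | umbelliferone (7-hydroxychromen-2-one) | Oc1ccc2ccc(=O)oc2c1 | starting material
2 | 7-hydroxy-8-iodochromen-2-one | Oc1ccc2ccc(=O)oc2c1I | intermediate
3 | 8-iodo-7-methoxychromen-2-one | COc1ccc2ccc(=O)oc2c1I | intermediate
4 | (E)-3-(tert-butyldimethylsilyloxy)-N,N-dimethylbuta-1,3-dien-1-amine | CN(C)/C=C/C(=C)O[Si](C)(C)C(C)(C)C | starting material
5 | methacrolein (2-methylprop-2-enal) | CC(=C)C=O | starting material
6 | (1S,2R)-4-(tert-butyldimethylsilyloxy)-2-(dimethylamino)-1-methylcyclohex-3-ene-1-carbaldehyde | O=C[C@@]1(C)CCC(O[Si](C)(C)C(C)(C)C)=C[C@H]1N(C)C | intermediate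
7 | (1R,6R)-3-(tert-butyldimethylsilyloxy)-6-ethenyl-N,N,6-trimethylcyclohex-2-en-1-amine | C=C[C@@]1(C)CCC(O[Si](C)(C)C(C)(C)C)=C[C@H]1N(C)C | intermediate
8 | (R)-4-ethenyl-4-methylcyclohex-2-en-1-one | C=C[C@@]1(C)CCC(=O)C=C1 | intermediate
9 | (4R)-4-ethenyl-1,4-dimethylcyclohex-2-en-1-ol, both carbinol epimers | C=C[C@@]1(C)CCC(C)(O)C=C1 | intermediate
10 | 8-{(E)-2-[(1R)-4-hydroxy-1,4-dimethylcyclohex-2-en-1-yl]ethenyl}-7-methoxychromen-2-one, both C4 epimers | COc1ccc2ccc(=O)oc2c1/C=C/[C@@]1(C)CCC(C)(O)C=C1 | intermediate
11 | 8-{(E)-2-[(1R)-2-chloro-1,4-dimethylcyclohex-3-en-1-yl]ethenyl}-7-methoxychromen-2-one, both C2 epimers | COc1ccc2ccc(=O)oc2c1/C=C/[C@@]1(C)CCC(C)=CC1Cl | intermediate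
12 | 8-{(E)-2-[(1R)-4-chloro-1,4-dimethylcyclohex-2-en-1-yl]ethenyl}-7-methoxychromen-2-one, both C4 epimers | COc1ccc2ccc(=O)oc2c1/C=C/[C@@]1(C)CCC(C)(Cl)C=C1 | intermediate
13 | (7-methoxy-2-oxochromen-8-yl)zinc iodide | COc1ccc2ccc(=O)oc2c1[Zn]I | intermediate
14 | 7-methoxy-8-{(E)-2-[(1R,2R)-2-(7-methoxy-2-oxochromen-8-yl)-1,4-dimethylcyclohex-3-en-1-yl]ethenyl}chromen-2-one (CNP0156435.1) | COc1ccc2ccc(=O)oc2c1/C=C/[C@@]1(C)CCC(C)=C[C@H]1c1c(OC)ccc2ccc(=O)oc12 | target

Total step count: 7. Longest linear sequence: 5 steps (steps 3 to 7, from 4 and 5 to 14).

Steps most likely to fail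

1. Step 7 (Proposed new method).
- What may go wrong: capture of the hindered allyl radical by the aryl–nickel complex may be slow, so that radical dimerisation and loss of hydrogen chloride from the chlorides take over. Facial discrimination by the ligand next to the quaternary carbon may also be weak.
- Fallback: known chemistry, stereospecific instead of stereoconvergent, from 10 back to 14.
- The two carbinol epimers of 10 are separated on silica.
- The epimer with the hydroxyl group trans to the styryl group F1 is acetylated (Ac2O, DMAP, Et3N, CH2Cl2) to the tertiary allylic acetate F2.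
- This acetate undergoes a palladium-catalysed Negishi allyl–aryl coupling with 13 (Pd(PPh3)4, THF, 40 °C).
- Ionisation anti to the acetate places palladium on the styryl face. Transfer of the aryl group from palladium to the less substituted terminus C2 on that face should give 14.
- The other epimer is re-equilibrated with dilute aqueous acid and fed back.

2. Step 6.
- What may go wrong: the tertiary allylic alcohol may ionise or dehydrate at the temperature that the di-ortho-substituted iodide needs for oxidative addition and insertion.
- Fallback: from 8 back to 10, with the order of the two bond formations exchanged.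
- The Heck reaction is run on the robust enone 8 with 3 to give the styryl enone F3.
- The methyl group is then brought in with the organocerium reagent from MeLi and CeCl3 (THF, −78 °C). This reagent should add to the ketone much faster than to the coumarin lactone and gives 10.

3. Step 3.
- What may go wrong: enantiofacial discrimination by the hydrogen-bond donor may be insufficient, or turnover at −80 °C may stall.
- Fallback: from 4 and 5 back to 8, with resolution in place of asymmetric catalysis.
- The uncatalysed Diels–Alder reaction (toluene, rt) gives the racemic cis adduct F4.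
- The conditions of step 4 convert it through the racemic vinyl silyl enol ether amine F5 into the racemic enone F6.
- This enone is resolved by preparative chromatography on a chiral stationary phase to give 8.

Further compounds
F1 | step 7 | 8-{(E)-2-[(1R,4S)-4-hydroxy-1,4-dimethylcyclohex-2-en-1-yl]ethenyl}-7-methoxychromen-2-one | COc1ccc2ccc(=O)oc2c1/C=C/[C@@]1(C)CC[C@](C)(O)C=C1
F2 | step 7 | (1S,4R)-4-[(E)-2-(7-methoxy-2-oxochromen-8-yl)ethenyl]-1,4-dimethylcyclohex-2-en-1-yl acetate | COc1ccc2ccc(=O)oc2c1/C=C/[C@@]1(C)CC[C@](C)(OC(C)=O)C=C1
F3 | step 6 | 7-methoxy-8-{(E)-2-[(1R)-1-methyl-4-oxocyclohex-2-en-1-yl]ethenyl}chromen-2-one | COc1ccc2ccc(=O)oc2c1/C=C/[C@@]1(C)CCC(=O)C=C1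
F4 | step 3 | rac-cis-4-(tert-butyldimethylsilyloxy)-2-(dimethylamino)-1-methylcyclohex-3-ene-1-carbaldehyde | O=CC1(C)CCC(O[Si](C)(C)C(C)(C)C)=CC1N(C)C
F5 | step 3 | rac-cis-3-(tert-butyldimethylsilyloxy)-6-ethenyl-N,N,6-trimethylcyclohex-2-en-1-amine | C=CC1(C)CCC(O[Si](C)(C)C(C)(C)C)=CC1N(C)C
F6 | step 3 | rac-4-ethenyl-4-methylcyclohex-2-en-1-one | C=CC1(C)CCC(=O)C=C1
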